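With 0.600 equiv of partner, the limiting reagent, target cannot take up the whole of the starting material charged, and the north run does not even keep what it makes: 24.8 % at 3.00 min has shrunk to 4.7 % at 25.0 min, a loss that reads 0.0756 /min. The west run, at 5 mM, reads 0.0688 /min. Run back to the start, the north run gives a front of 31.1 % target. The north-west run, with half the partner, shows half the target at 3.00 min, so we take target made as proportional to partner put in.

| setting | north | west | south-west | north-west | gamma | delta | beta |
|---|---|---|---|---|---|---|---|
| starting material | 10 mM | 5 mM | 7.5 mM | 10 mM | 10 mM | 10 mM | 10 mM |
| partner | 0.60 equiv | 0.60 equiv | 0.60 equiv | 0.30 equiv | 0.600 equiv | 0.600 equiv | 0.600 equiv (fed, over 20 min) |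
| second substrate | 5 equiv | 5 equiv | 5 equiv | 5 equiv | 5.00 equiv | 5.00 equiv (fed, over 20 min) | 5.00 equiv |
| remark | run made earlier | run made earlier | run made earlier | run made earlier | everything together at the start | all else is in the flask from the start; the feed brings no volume worth counting | all else is in the flask from the start; the feed brings no volume worth counting |
| time |  |  |  |  | 25 min | 25 min | 25 min |

| run | time / min | target / % |
|---|---|---|
| north | 3.00 | 24.8 |
| north | 8.00 | 15.9 |
| north | 15.0 | 9.9 |
| north | 25.0 | 4.7 |
| west | 2.00 | 18.7 |
| west | 5.00 | 18.2 |
| west | 10.0 | 12.9 |
| west | 25.0 | 4.6 |
| south-west | 6.00 | 18.2 |
| south-west | 12.0 | 11.5 |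
| south-west | 20.0 | 6.8 |
| south-west | 25.0 | 5.2 |
| north-west | 3.00 | 13.4 |
| north-west | 8.00 | 9.3 |
| north-west | 15.0 | 5.5 |
| north-west | 25.0 | 2.4 |

(scatter of a reading: 0.3 percentage points)

- the analysis behind the earlier runs scatters by 0.3 percentage points, standard deviation
- steps under discussion: starting material + partner <-> target; second substrate + partner <-> second product; target -> over-reaction product; 2 partner -> self-condensation product

- the best flask by amount of target, in percent of the starting material charged; "all alike" if 1.5 percentage points covers them all (gamma / delta / beta / all alike)
- amount of target at the end, in percent of the starting material charged, gamma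
- amount of target at the end, in percent of the starting material charged, delta
- amount of target at the end, in percent of the starting material charged, beta

Beta has two extremes we can solve in the head. The whole charge of partner at the start is gamma, the north run over again: 4.7 %. The whole charge dropped in as the feed ends leaves the front 5.00 min of decay: 21.3 %. The steady feed lies between, each portion ageing for its own time. Divide the rate at which the feed makes target, the front spread over 20 min, by the fractional loss, and time drops out: this is the standing level, 20.6 %, where making balances loss. On this reckoning beta climbs towards it, reaches 16.0 % as the feed stops, and decays to 11.0 %, which is more than gamma's figure and less than the late extreme. Delta has its partner in from the start, so we put it near gamma, and our beta stands higher.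

The forecast has gamma 4.7 %, delta 9.5 % and beta 10.3 %, parting from us on delta: “Beta narrowly beats delta.”

The flasks give gamma 4.51 %, delta 3.85 % and beta 10.8 %, so beta is best, and delta ends below gamma.

    starting material + partner ⇌ target (K = 300 /M, k = 97.0 /M/min)
    second substrate + partner ⇌ second product (K = 9.00 /M, k = 14.0 /M/min)
    target → over-reaction product (k = 0.130 /min)
    2 partner → self-condensation product (k = 14.0 /M/min)

Take a neighbouring beta flask with 0.240 equiv of partner, its other charges and its time unchanged. We scale the front with the partner, so the standing level becomes 8.23 %. The same climb over 20 min and the same 5.00 min of decay then give 4.40 %. That neighbour ends with 80 % of its starting material unbound and 5.01 % of target.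

The readings stem from a simulated flask with constants of no real substance; noise was put on by code.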